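**Retrosynthetic overview**

1. Labels: ring A = C1 (CH bearing the chain C1′–C2′–C3′), C2 (C=CH2), C3 (CHBr), C4 (CH2), C5 (CHBr), C6 (CMe2). Target 23 ⇐ silyl ether 22 ⇐ bromide-for-oxygen inversions at C5 (neopentyl triflate) and C3 (Appel) ⇐ diol 19 ⇐ ketone 17 (hydride at C5, SeO2 at C3).
2. Feature used: in ring A, C1, C2 and the exocyclic CH2 form an allyl unit whose substituted terminus C1 is bonded to quaternary C6, and C6 is the α-carbon of a C5 carbonyl (the later neopentyl bromide carbon). The C1–C6 bond is therefore cut to an allylic carbonate and the C6 enolate of an isopropyl ketone.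
3. Ring A, the only ring, is closed by this bond (13 → 15) with zerovalent palladium. C1 and the exocyclic carbon are both five bonds from C6, so ring size cannot choose between them; a benzyldimethylsilyl group on the exocyclic carbon directs the enolate to C1 and is removed in the next step.
4. Precursor 13 ⇐ nickel-catalysed reductive coupling of aldehyde 4 (from (S)-linalool; brings C3′ and C1) with silylalkynyl ketone 11 (from 3-methylbutan-2-one and silylated propargyl bromide 8).

Key step: step 7

Assumption: the chiral diphosphine BINAP is taken as the enantiomer that gives the (S) configuration at ring carbon C1 of 15.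

**Route**

Step 1
Reactants: 1 (S)-linalool
Product: 2 triethyl{[(3S)-3,7-dimethylocta-1,6-dien-3-yl]oxy}silane
Conditions: Et3SiOTf, 2,6-lutidine, CH2Cl2, −78 → 0 °C
Reagents that add atoms: triethylsilyl trifluoromethanesulfonate, CC[Si](CC)(CC)OS(=O)(=O)C(F)(F)F
Why: A silyl triflate with a hindered pyridine base silylates the tertiary allylic alcohol without ionizing it (silyl ether formation), and C3′ is untouched.

Step 2
Reactants: 2 triethyl{[(3S)-3,7-dimethylocta-1,6-dien-3-yl]oxy}silane
Product: 4 (4S)-4-methyl-4-(triethylsilyloxy)hex-5-enal, via ozonide 3 (not isolated)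
Conditions: O3 (to Sudan Red 7B end point), CH2Cl2, −78 °C; PPh3, −78 °C → rt
Reagents that add atoms: ozone, [O-][O+]=O
Why: Ozone reacts much faster with the electron-rich trisubstituted alkene than with the vinyl group, so titration to the indicator end point and reduction of the ozonide should give the aldehyde that holds C1, C1′, C2′ and C3′ (chemoselective ozonolysis).

Step 3
Reactants: 5 3-bromoprop-1-yne; 6 benzyl(chloro)dimethylsilane
Product: 8 benzyl(3-bromoprop-1-yn-1-yl)dimethylsilane, via lithium acetylide 7 (not isolated)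
Conditions: n-BuLi, Et2O, −78 °C; then 6, −78 → 0 °C
Reagents that add atoms: none
Why: Low-temperature deprotonation of the acetylenic C–H and C-silylation of the lithium acetylide is the standard access to 3-silylpropargyl bromides.

Step 4
Reactants: 9 3-methylbutan-2-one; 8 benzyl(3-bromoprop-1-yn-1-yl)dimethylsilane
Product: 11 7-[benzyl(dimethyl)silyl]-2-methylhept-6-yn-3-one, via lithium enolate 10 (not isolated)
Conditions: LiN(iPr)2, THF, −78 °C; then 8, −78 → 0 °C
Reagents that add atoms: none
Why: The amide base removes a methyl proton under kinetic control and the enolate is alkylated by the reactive propargylic bromide (kinetic enolate alkylation), which places C3 and C4 between the alkyne and the C5 carbonyl.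

Step 5
Reactants: 4 (4S)-4-methyl-4-(triethylsilyloxy)hex-5-enal; 11 7-[benzyl(dimethyl)silyl]-2-methylhept-6-yn-3-one
Product: 12 (6E,10S)-6-{[benzyl(dimethyl)silyl]methylidene}-7-hydroxy-2,10-dimethyl-10-(triethylsilyloxy)dodec-11-en-3-one
Conditions: Ni(cod)2 (10 mol %), PBu3 (20 mol %), Et3B, toluene, rt
Reagents that add atoms: none
Why: Nickel-catalysed reductive alkyne–aldehyde coupling forms the C1–C2 bond at the alkyne carbon remote from silicon and delivers hydrogen cis to the new bond, so the E vinylsilane should result and the aldehyde should react in preference to the ketone; C1 (chain C7) forms without control and both epimers are carried on.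

Step 6
Reactants: 12 (6E,10S)-6-{[benzyl(dimethyl)silyl]methylidene}-7-hydroxy-2,10-dimethyl-10-(triethylsilyloxy)dodec-11-en-3-one
Product: 13 (6E,10S)-6-{[benzyl(dimethyl)silyl]methylidene}-2,10-dimethyl-3-oxo-10-(triethylsilyloxy)dodec-11-en-7-yl methyl carbonate
Conditions: ClCO2Me, pyridine, DMAP (cat.), CH2Cl2, 0 °C
Reagents that add atoms: methyl chloroformate, COC(=O)Cl
Why: Acylation of the secondary allylic alcohol with a chloroformate (carbonate formation) installs the leaving group for π-allyl formation, and the ketone and both silyl groups are inert.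

Step 7
Reactants: 13 (6E,10S)-6-{[benzyl(dimethyl)silyl]methylidene}-2,10-dimethyl-3-oxo-10-(triethylsilyloxy)dodec-11-en-7-yl methyl carbonate
Product: 15 (3S)-4-{[benzyl(dimethyl)silyl]methylidene}-2,2-dimethyl-3-[(3S)-3-methyl-3-(triethylsilyloxy)pent-4-en-1-yl]cyclohexan-1-one, via lithium enolate 14 (not isolated)
Conditions: Pd2(dba)3·CHCl3 (5 mol %), BINAP (12 mol %; enantiomer chosen for the (S) configuration at C1), LiCl, THF, 0 °C; LiN(SiMe3)2 (1.05 equiv, slow addition), 0 °C → rt
Reagents that add atoms: none
Why: Proposed new method: zerovalent palladium should ionize the C1 carbonate with inversion to a π-allyl spanning C1, C2 and the silylated exocyclic carbon, and the C6 enolate should attack C1 anti to the metal; the closest known reaction type is the palladium-catalysed asymmetric allylic alkylation of lithium ketone enolates through equilibrating π-allyl diastereomers (Tsuji–Trost), not yet shown for ring closure at a substituted terminus by a tetrasubstituted enolate. Ring A closes in a six-membered mode in which C1 and C2 become ring atoms and the third allyl carbon stays exocyclic. Both allyl termini lie five bonds from C6, so the silyl group is what secures C1 over the exocyclic carbon: nucleophiles are known to attack silyl-substituted π-allylpalladium complexes at the carbon remote from silicon. The new stereocenter C1 is set by the BINAP-bound metal, because σ-allyl formation at the silyl-bearing carbon moves palladium to the other face of C1; both carbonate epimers should then reach the ligand-preferred complex and differ only in vinylsilane geometry, which step 8 erases. Slow addition of the base keeps enolization reversible, only the C6 enolate can close a six-membered ring (the C4 enolate would give a cyclobutane), and O-allylation is reversible under the catalyst.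

Step 8
Reactants: 15 (3S)-4-{[benzyl(dimethyl)silyl]methylidene}-2,2-dimethyl-3-[(3S)-3-methyl-3-(triethylsilyloxy)pent-4-en-1-yl]cyclohexan-1-one
Product: 16 (3R)-3-[(3S)-3-hydroxy-3-methylpent-4-en-1-yl]-2,2-dimethyl-4-methylidenecyclohexan-1-one
Conditions: Bu4NF (4 equiv), THF, 0 °C → rt
Reagents that add atoms: none
Why: Fluoride cleaves the benzyl–silicon bond and the activated silicon is then lost from the vinyl carbon by protodesilylation without alkene migration (known for alkenyl benzyldimethylsilanes), so both vinylsilane isomers should converge on the methylidene group while the triethylsilyl ether is cleaved as well.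

Step 9
Reactants: 16 (3R)-3-[(3S)-3-hydroxy-3-methylpent-4-en-1-yl]-2,2-dimethyl-4-methylidenecyclohexan-1-one
Product: 17 (3R)-2,2-dimethyl-4-methylidene-3-[(3S)-3-methyl-3-(triethylsilyloxy)pent-4-en-1-yl]cyclohexan-1-one
Conditions: Et3SiOTf, 2,6-lutidine, CH2Cl2, −78 °C
Reagents that add atoms: triethylsilyl trifluoromethanesulfonate, CC[Si](CC)(CC)OS(=O)(=O)C(F)(F)F
Why: At low temperature the silyl triflate re-protects the tertiary alcohol faster than it enol-silylates the hindered ketone (silyl ether formation).

Step 10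
Reactants: 17 (3R)-2,2-dimethyl-4-methylidene-3-[(3S)-3-methyl-3-(triethylsilyloxy)pent-4-en-1-yl]cyclohexan-1-one
Product: 18 (1S,3R)-2,2-dimethyl-4-methylidene-3-[(3S)-3-methyl-3-(triethylsilyloxy)pent-4-en-1-yl]cyclohexan-1-ol
Conditions: NaBH4, MeOH, −20 → 0 °C
Reagents that add atoms: none
Why: Hydride should add to the C5 carbonyl along the axial trajectory on the face opposite the axial C6 methyl group (borohydride reduction of a 2,2-dimethylcyclohexanone), giving the equatorial alcohol cis to the equatorial chain.

Step 11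
Reactants: 18 (1S,3R)-2,2-dimethyl-4-methylidene-3-[(3S)-3-methyl-3-(triethylsilyloxy)pent-4-en-1-yl]cyclohexan-1-ol
Product: 19 (1S,3S,5S)-4,4-dimethyl-6-methylidene-5-[(3S)-3-methyl-3-(triethylsilyloxy)pent-4-en-1-yl]cyclohexane-1,3-diol
Conditions: SeO2 (0.3 equiv), t-BuOOH, CH2Cl2, 0 °C → rt
Reagents that add atoms: selenium dioxide (oxygen carrier), O=[Se]=O; tert-butyl hydroperoxide (terminal oxidant), CC(C)(C)OO
Why: Allylic hydroxylation by SeO2 (ene reaction then [2,3]-sigmatropic shift) prefers the ring CH2 at C3 over the hindered methine C1, and in the chair locked by the cis equatorial groups at C1 and C5 oxygen should be delivered axially, giving the C3 alcohol trans to the chain.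

Step 12
Reactants: 19 (1S,3S,5S)-4,4-dimethyl-6-methylidene-5-[(3S)-3-methyl-3-(triethylsilyloxy)pent-4-en-1-yl]cyclohexane-1,3-diol
Product: 20 (1S,3S,5R)-5-bromo-2,2-dimethyl-4-methylidene-3-[(3S)-3-methyl-3-(triethylsilyloxy)pent-4-en-1-yl]cyclohexan-1-ol
Conditions: PPh3 (1.2 equiv), CBr4 (1.2 equiv), 2,6-lutidine, CH2Cl2, −20 → 0 °C
Reagents that add atoms: tetrabromomethane, BrC(Br)(Br)Br
Why: Appel bromination through the alkoxyphosphonium ion pair should replace the axial allylic hydroxyl at C3 with inversion (SN2) to give the equatorial bromide cis to the chain, phosphonium activation being known to convert secondary allylic alcohols with little transposition to the alkene terminus, while the hindered neopentyl C5 hydroxyl should not react at this temperature.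

Step 13
Reactants: 20 (1S,3S,5R)-5-bromo-2,2-dimethyl-4-methylidene-3-[(3S)-3-methyl-3-(triethylsilyloxy)pent-4-en-1-yl]cyclohexan-1-ol
Product: 22 triethyl{[(3S)-5-[(1S,3R,5R)-3,5-dibromo-2,2-dimethyl-6-methylidenecyclohexyl]-3-methylpent-1-en-3-yl]oxy}silane, via triflate 21 (not isolated)
Conditions: Tf2O, 2,6-lutidine, CH2Cl2, −78 → −30 °C; Bu4NBr, toluene, −30 → 0 °C
Reagents that add atoms: tetrabutylammonium bromide, CCCC[N+](CCCC)(CCCC)CCCC.[Br-]
Why: The neopentyl C5 triflate should be displaced by bromide with inversion (SN2), the nucleophile entering axially on the face that carries only hydrogen at C1 and C3, to give the axial bromide trans to the chain; the equatorial C3 bromide lies in the nodal plane of the exocyclic alkene and should therefore resist exchange and transposition.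

Step 14
Reactants: 22 triethyl{[(3S)-5-[(1S,3R,5R)-3,5-dibromo-2,2-dimethyl-6-methylidenecyclohexyl]-3-methylpent-1-en-3-yl]oxy}silane
Product: 23 (3S)-5-[(1S,3R,5R)-3,5-dibromo-2,2-dimethyl-6-methylidenecyclohexyl]-3-methylpent-1-en-3-ol
Conditions: HF·pyridine, pyridine, THF, 0 °C
Reagents that add atoms: none
Why: Buffered HF·pyridine cleaves the triethylsilyl ether (desilylation) without a base that could eliminate or displace the two secondary bromides.

**Compound list**

1 | (S)-linalool, (3S)-3,7-dimethylocta-1,6-dien-3-ol | C=C[C@@](C)(O)CCC=C(C)C | starting material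
2 | triethyl{[(3S)-3,7-dimethylocta-1,6-dien-3-yl]oxy}silane | C=C[C@@](C)(O[Si](CC)(CC)CC)CCC=C(C)C | intermediate
3 | 3,3-dimethyl-5-[(3S)-3-methyl-3-(triethylsilyloxy)pent-4-en-1-yl]-1,2,4-trioxolane (ozonide, not isolated) | C=C[C@@](C)(O[Si](CC)(CC)CC)CCC1OOC(C)(C)O1 | intermediate
4 | (4S)-4-methyl-4-(triethylsilyloxy)hex-5-enal | C=C[C@@](C)(O[Si](CC)(CC)CC)CCC=O | intermediate
5 | 3-bromoprop-1-yne (propargyl bromide) | C#CCBr | starting material
6 | benzyl(chloro)dimethylsilane | C[Si](C)(Cl)Cc1ccccc1 | starting material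
7 | (3-bromoprop-1-yn-1-yl)lithium (not isolated) | [Li]C#CCBr | intermediate
8 | benzyl(3-bromoprop-1-yn-1-yl)dimethylsilane | BrCC#C[Si](C)(C)Cc1ccccc1 | intermediate
9 | 3-methylbutan-2-one | CC(C)C(C)=O | starting material
10 | lithium 3-methylbut-1-en-2-olate (not isolated) | [Li]OC(=C)C(C)C | intermediate
11 | 7-[benzyl(dimethyl)silyl]-2-methylhept-6-yn-3-one | CC(C)C(=O)CCC#C[Si](C)(C)Cc1ccccc1 | intermediate
12 | (6E,10S)-6-{[benzyl(dimethyl)silyl]methylidene}-7-hydroxy-2,10-dimethyl-10-(triethylsilyloxy)dodec-11-en-3-one, both epimers at C7 (ring carbon C1) | C=C[C@@](C)(O[Si](CC)(CC)CC)CCC(O)/C(=C/[Si](C)(C)Cc1ccccc1)CCC(=O)C(C)C | intermediate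
13 | (6E,10S)-6-{[benzyl(dimethyl)silyl]methylidene}-2,10-dimethyl-3-oxo-10-(triethylsilyloxy)dodec-11-en-7-yl methyl carbonate, both epimers at C7 (ring carbon C1) | C=C[C@@](C)(O[Si](CC)(CC)CC)CCC(OC(=O)OC)/C(=C/[Si](C)(C)Cc1ccccc1)CCC(=O)C(C)C | intermediate
14 | lithium enolate of 13 at the isopropyl carbon C6 (not isolated) | C=C[C@@](C)(O[Si](CC)(CC)CC)CCC(OC(=O)OC)/C(=C/[Si](C)(C)Cc1ccccc1)CCC(O[Li])=C(C)C | intermediate
15 | (3S)-4-{[benzyl(dimethyl)silyl]methylidene}-2,2-dimethyl-3-[(3S)-3-methyl-3-(triethylsilyloxy)pent-4-en-1-yl]cyclohexan-1-one, vinylsilane geometry not defined | C=C[C@@](C)(O[Si](CC)(CC)CC)CC[C@@H]1C(=C[Si](C)(C)Cc2ccccc2)CCC(=O)C1(C)C | intermediate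
16 | (3R)-3-[(3S)-3-hydroxy-3-methylpent-4-en-1-yl]-2,2-dimethyl-4-methylidenecyclohexan-1-one | C=C[C@@](C)(O)CC[C@@H]1C(=C)CCC(=O)C1(C)C | intermediate
17 | (3R)-2,2-dimethyl-4-methylidene-3-[(3S)-3-methyl-3-(triethylsilyloxy)pent-4-en-1-yl]cyclohexan-1-one | C=C[C@@](C)(O[Si](CC)(CC)CC)CC[C@@H]1C(=C)CCC(=O)C1(C)C | intermediate
18 | (1S,3R)-2,2-dimethyl-4-methylidene-3-[(3S)-3-methyl-3-(triethylsilyloxy)pent-4-en-1-yl]cyclohexan-1-ol | C=C[C@@](C)(O[Si](CC)(CC)CC)CC[C@@H]1C(=C)CC[C@H](O)C1(C)C | intermediate
19 | (1S,3S,5S)-4,4-dimethyl-6-methylidene-5-[(3S)-3-methyl-3-(triethylsilyloxy)pent-4-en-1-yl]cyclohexane-1,3-diol | C=C[C@@](C)(O[Si](CC)(CC)CC)CC[C@@H]1C(=C)[C@@H](O)C[C@H](O)C1(C)C | intermediate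
20 | (1S,3S,5R)-5-bromo-2,2-dimethyl-4-methylidene-3-[(3S)-3-methyl-3-(triethylsilyloxy)pent-4-en-1-yl]cyclohexan-1-ol | C=C[C@@](C)(O[Si](CC)(CC)CC)CC[C@@H]1C(=C)[C@H](Br)C[C@H](O)C1(C)C | intermediate
21 | (1S,3S,5R)-5-bromo-2,2-dimethyl-4-methylidene-3-[(3S)-3-methyl-3-(triethylsilyloxy)pent-4-en-1-yl]cyclohexyl trifluoromethanesulfonate (not isolated) | C=C[C@@](C)(O[Si](CC)(CC)CC)CC[C@@H]1C(=C)[C@H](Br)C[C@H](OS(=O)(=O)C(F)(F)F)C1(C)C | intermediate
22 | triethyl{[(3S)-5-[(1S,3R,5R)-3,5-dibromo-2,2-dimethyl-6-methylidenecyclohexyl]-3-methylpent-1-en-3-yl]oxy}silane | C=C[C@@](C)(O[Si](CC)(CC)CC)CC[C@@H]1C(=C)[C@H](Br)C[C@@H](Br)C1(C)C | intermediate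
23 | (3S)-5-[(1S,3R,5R)-3,5-dibromo-2,2-dimethyl-6-methylidenecyclohexyl]-3-methylpent-1-en-3-ol | C=C[C@@](C)(O)CC[C@@H]1C(=C)[C@H](Br)C[C@@H](Br)C1(C)C | target

**Step count and risks**

Total steps: 14. Longest linear sequence: 12 steps (5 → 8 → 11 → 12 → 13 → 15 → 16 → 17 → 18 → 19 → 20 → 22 → 23; the branch from 1 is equally long).

Most likely to fail:

1. Step 7 (Proposed new method). Ionization of the hindered trisubstituted allyl carbonate may be slow and be followed by β-hydride loss to dienes. Face exchange of the π-allyl may be slower than enolate attack, so that each carbonate epimer transfers its own configuration and stereoconvergence is lost. The C4 enolate may be consumed in intermolecular reactions.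
Fallback with known chemistry, setting out from bromide 8 and aldehyde 4 and coming back at 15: a sulfone-stabilized carbanion takes the place of the ketone enolate, so that the cyclization runs in the established soft-nucleophile regime of the Tsuji–Trost reaction, where attack remote from silicon and ligand control over equilibrating π-allyl complexes are documented. 3-Chlorobutan-2-one and PhSO2Na (DMF) give 3-(phenylsulfonyl)butan-2-one F1. Its dianion (NaH, then n-BuLi, THF) is alkylated at the methyl carbon by 8 to give 7-[benzyl(dimethyl)silyl]-2-(phenylsulfonyl)hept-6-yn-3-one F2. Coupling with 4 under the conditions of step 5 gives the allylic alcohol F3, and methyl chloroformate gives the carbonate F4. Pd2(dba)3·CHCl3 and BINAP (whichever enantiomer gives the required C1 configuration) in THF without added base (the methoxide released on ionization deprotonates the sulfonyl ketone) close ring A at C1 to give the 2-methyl-2-(phenylsulfonyl)cyclohexanone F5. Lithium naphthalenide (THF, −78 °C) cleaves the C–S bond to the C6 lithium enolate, which MeI methylates in the same flask to give 15.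

2. Step 13. The neopentyl triflate may ionize with 1,2-shift of the antiperiplanar C6–C1 bond (ring contraction) or eliminate before the slow SN2 takes place, and bromide ion may exchange or transpose the allylic C3 bromide during a long reaction.
Fallback, setting out from 18 and coming back at 22: the C5 bromide is made first, by phosphonium activation, which does not pass through a free cation, and before any allylic bromide exists. PPh3, CBr4 and 2,6-lutidine in MeCN at 60 °C should convert 18 with inversion into the axial C5 bromide F6. SeO2 and t-BuOOH then hydroxylate C3 to give F7, oxygen being delivered anti to the C1 chain (the chair is no longer locked, so a minor C3 epimer may have to be removed by chromatography). Appel bromination as in step 12 gives 22, so that the allylic C–Br bond is the last one formed.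

3. Step 11. The allylic alcohol may be over-oxidized to the enone, hydrogen may be abstracted at C1 in place of C3, or oxygen may be delivered to both faces of C3.
Fallback, setting out from 18 and coming back at 19: the C3 stereocenter is set by reduction and not by the hydroxylation. SeO2 with excess t-BuOOH, followed by MnO2 in CH2Cl2, takes all C3-oxidized material to the cross-conjugated enone F8 without touching the non-allylic C5 hydroxyl. Me4NBH(OAc)3 (AcOH, MeCN, −20 °C) then binds to the C5 hydroxyl and delivers hydride to the C3 carbonyl from the same face, giving the anti 1,3-diol 19 with 1,2-selectivity.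

Further compounds
F1 | step 7 | 3-(phenylsulfonyl)butan-2-one | CC(=O)C(C)S(=O)(=O)c1ccccc1
F2 | step 7 | 7-[benzyl(dimethyl)silyl]-2-(phenylsulfonyl)hept-6-yn-3-one | CC(C(=O)CCC#C[Si](C)(C)Cc1ccccc1)S(=O)(=O)c1ccccc1
F3 | step 7 | (6E,10S)-6-{[benzyl(dimethyl)silyl]methylidene}-7-hydroxy-10-methyl-2-(phenylsulfonyl)-10-(triethylsilyloxy)dodec-11-en-3-one, epimers at C2 and C7 | C=C[C@@](C)(O[Si](CC)(CC)CC)CCC(O)/C(=C/[Si](C)(C)Cc1ccccc1)CCC(=O)C(C)S(=O)(=O)c1ccccc1
F4 | step 7 | (6E,10S)-6-{[benzyl(dimethyl)silyl]methylidene}-10-methyl-3-oxo-2-(phenylsulfonyl)-10-(triethylsilyloxy)dodec-11-en-7-yl methyl carbonate, epimers at C2 and C7 | C=C[C@@](C)(O[Si](CC)(CC)CC)CCC(OC(=O)OC)/C(=C/[Si](C)(C)Cc1ccccc1)CCC(=O)C(C)S(=O)(=O)c1ccccc1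
F5 | step 7 | 4-{[benzyl(dimethyl)silyl]methylidene}-2-methyl-3-[(3S)-3-methyl-3-(triethylsilyloxy)pent-4-en-1-yl]-2-(phenylsulfonyl)cyclohexan-1-one, ring carbon C1 configured as in 15, epimers at the sulfonyl carbon | C=C[C@@](C)(O[Si](CC)(CC)CC)CC[C@@H]1C(=C[Si](C)(C)Cc2ccccc2)CCC(=O)C1(C)S(=O)(=O)c1ccccc1
F6 | step 13 | triethyl{[(3S)-5-[(1R,3R)-3-bromo-2,2-dimethyl-6-methylidenecyclohexyl]-3-methylpent-1-en-3-yl]oxy}silane | C=C[C@@](C)(O[Si](CC)(CC)CC)CC[C@@H]1C(=C)CC[C@@H](Br)C1(C)C
F7 | step 13 | (1S,3R,5R)-5-bromo-4,4-dimethyl-2-methylidene-3-[(3S)-3-methyl-3-(triethylsilyloxy)pent-4-en-1-yl]cyclohexan-1-ol | C=C[C@@](C)(O[Si](CC)(CC)CC)CC[C@@H]1C(=C)[C@@H](O)C[C@@H](Br)C1(C)C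
F8 | step 11 | (3S,5S)-5-hydroxy-4,4-dimethyl-2-methylidene-3-[(3S)-3-methyl-3-(triethylsilyloxy)pent-4-en-1-yl]cyclohexan-1-one | C=C[C@@](C)(O[Si](CC)(CC)CC)CC[C@@H]1C(=C)C(=O)C[C@H](O)C1(C)C
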